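## Structural features

Gnetupendin B (17) consists of three benzene rings and has no stereocentre. No stereocentres therefore stand next to each other, and the only stereo-element is the E double bond C7=C8. Ring A is a resorcinol (C1 to C6, OH on C3 and C5, H on C4 and C6). Ring B is a 4-hydroxy-3-methoxyphenyl group and ring C a 3,4-dihydroxyphenyl group. Ring B is joined to C1 of ring A through C7=C8 (C7 on ring A). Ring C is joined to the neighbouring C2 through the single methylene carbon C9, so ring A is 1,2,3,5-tetrasubstituted with three contiguous substituents (styryl on C1, benzyl on C2, OH on C3).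

The fragile parts are three:
- the catechol of ring C, which is sensitive to air and base;
- the electron-rich stilbene double bond, which can be protonated at C7, isomerised by light, or hydrogenated;
- the single methyl ether on ring B, which forbids a global demethylation at the end.

The real difficulty is regiochemical. On a preformed 5-styrylresorcinol, C2/C6 and C4 are all activated by both hydroxyl groups. A benzyl electrophile therefore has no built-in reason to enter once, and only next to the styryl arm.

The key step exploits the O,H,O,H pattern on ring A atoms C3–C4–C5–C6, which is that of a 1,3-dioxygenated diene, while C1 and C2 carry the two carbon arms. C1≡C2 can therefore be an alkyne that already links rings B and C. C9, raised to a ketone, serves as activator and as regiochemical director of that alkyne. Because it ends up ortho to the C3 hydroxyl, it is also easy to return to CH2.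

## Logic of the disconnections

**17 to 16.** The bonds cut are the three O–CH2Ph bonds on the oxygens of rings B and C. The catechol and the ring B phenol must be masked against the Grignard reagent, the oxidant and the base used earlier. The gain is that both masked aldehydes (1 and 3) can be bought, so no protection step is spent. The demand is a debenzylation that uses no hydrogen (C7=C8) and leaves O–CH3 alone.

**16 to 13 and 12.** The bonds cut are the two C9–H bonds (C9 goes back to C=O) and, from 13 to 12, the two O–C(=O) bonds on the ring A oxygens. The carbonyl group is added in retrosynthesis because the next disconnection needs an acceptor exactly on C9. The gain is that the C3 oxygen, ortho to C9, provides a specific exit through an ortho-quinone methide. The demand is a reduction that works without acid, since a C9 cation could be caught by the styryl arm and C7=C8 could be protonated.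

**12 to 7 and 9 (key).** The bonds cut are C1–C6 and C2–C3 of ring A. In one sentence: ring A is not bought but made last, by an Alder–Rickert reaction on the open-chain ynone 7, in which rings B and C are already joined through C8=C7–C1≡C2–C9(=O). All four substituents of ring A are placed by one orientation of a polarised diene on a polarised alkyne, so no choice among C2, C4 and C6 ever arises. The gain is a linear precursor with no substituted central arene and a symmetric C6 partner. The demands are three:
- the alkyne must react and not C7=C8;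
- a single regiochemistry must result;
- the two-carbon bridge must leave cleanly.

**9 to 8.** The bonds cut are the two O–Si bonds. The diene is the doubly enolised form of a symmetric cyclic diketone. Its quaternary carbon prevents self-aromatisation and becomes part of the bridge that leaves. The demand is only a double O-silylation.

**7 to 6, then to 2 and 5.** First C9=O goes back to the carbinol. Then the C7–C1 bond, between the alkene carbon and the alkyne carbon, is cut. This is the natural seam between an sp2 and an sp carbon and splits the chain into two pieces of similar size. The demand is a coupling that retains the E geometry and tolerates a free propargylic alcohol.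

**5 to 3 and 4.** The bond cut is C9–C2, between the carbinol carbon and the alkyne carbon. A non-enolisable aromatic aldehyde and an ethynyl anion equivalent are the simplest partners. The stereocentre formed is of no consequence.

**2 to 1.** The bond cut is C7=C8. A one-carbon iodomethylenation of the aldehyde sets the E geometry and installs the coupling handle together. The demand is E selectivity, because every later step only carries this geometry along.

## Other disconnections considered

**Alternative 1:** This is the first idea that comes to mind. It cuts C2–C9 on a preformed resorcinol and C7=C8 by olefination.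
- *Short version.* Isorhapontigenin A1 is benzylated under acid with 3,4-dihydroxybenzyl alcohol A2 through its para-quinone methide.
- *Protected version.* 2-[3,4-Bis(benzyloxy)benzyl]-3,5-bis(benzyloxy)benzaldehyde A3 is joined to a ring B phosphonate by a Horner–Wadsworth–Emmons reaction.
- *Ground for preferring the chosen plan.* In A1 the positions C2/C6 and C4 are all ortho/para to both hydroxyl groups, and the wanted one is the most crowded. The monoalkylated product is no less nucleophilic than A1. The same acid can protonate C7=C8. A3 only moves the problem back to the making of a 1,2,3,5-tetrasubstituted arene and adds protection steps. In the chosen plan the substitution pattern follows from orbital polarisation and not from competition among similar ring positions.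

**Alternative 2:** This cuts C1–C7 and C2–C9 together.
- *Forward key step.* A palladium-catalysed three-component coupling joins the aryne released by fluoride from 3,5-bis(benzyloxy)-2-(trimethylsilyl)phenyl triflate A4, 3,4-bis(benzyloxy)benzyl bromide A5 and 1-(benzyloxy)-4-ethenyl-2-methoxybenzene A6. It proceeds by carbopalladation of the aryne followed by a Heck reaction.
- *Ground for preferring the chosen plan.* The cut is very convergent, but the C3 oxygen polarises the aryne so that the migrating carbon group prefers C1 and the metal C2. That would exchange the two arms. Only steric repulsion between the ligands on palladium and the C3 substituent works in the wanted direction. An electron-rich styrene is also a poorer Heck acceptor than an acrylate, so oligomerisation of the aryne has time to compete. A4 itself needs several steps.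

**Alternative 3:** This cuts C1–C2 and C3–C4 of ring A.
- *Forward key step.* A Diels–Alder reaction joins 4-(benzyloxy)-6-[(E)-2-(4-benzyloxy-3-methoxyphenyl)ethenyl]-2H-pyran-2-one A7 to the siloxyalkyne {3-[3,4-bis(benzyloxy)phenyl]prop-1-yn-1-yl}oxy(triisopropyl)silane A8, with loss of carbon dioxide.
- *Ground for preferring the chosen plan.* The polarity is matched, since the nucleophilic alkyne carbon meets C6 of the pyrone, and C9 arrives as CH2. However, the 4-alkoxy group makes A7 a vinylogous carbonate with a high LUMO, so two donors would have to react with each other. The styryl diene of A7 offers a second reaction site. The forcing conditions would endanger A8. The chosen plan pays two extra steps for the ketone but pairs a strong donor with a true acceptor.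

Key step: step 6

Remark on the chemistry: 5, 6 and 10 are racemic, and their stereocentres are erased in steps 4 and 6, so no enantioselective step is needed. All styryl compounds are handled with exclusion of light.

## Steps

Step 1
Reactants: 1 4-(benzyloxy)-3-methoxybenzaldehyde
Product: 2 1-(benzyloxy)-4-[(E)-2-iodoethenyl]-2-methoxybenzene
Conditions: CrCl2 (6 equiv), CHI3 (2 equiv), THF, 0 °C to rt, dark
Reagents that add atoms: iodoform, C(I)(I)I
Why: Takai olefination; the geminal dichromium reagent formed from CHI3 and CrCl2 adds to the aldehyde, and elimination from the less crowded adduct should give the E iodoalkene. Benzyl and methyl ethers are inert to divalent chromium. This step sets the only stereo-element of the target.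

Step 2
Reactants: 3 3,4-bis(benzyloxy)benzaldehyde; 4 ethynylmagnesium bromide
Product: 5 (±)-1-[3,4-bis(benzyloxy)phenyl]prop-2-yn-1-ol
Conditions: THF, 0 °C to rt; then sat. aq NH4Cl
Reagents that add atoms: none
Why: 1,2-Addition of an alkynyl Grignard reagent to a non-enolisable aromatic aldehyde. The new carbinol centre is racemic and is erased in step 4.

Step 3
Reactants: 2 1-(benzyloxy)-4-[(E)-2-iodoethenyl]-2-methoxybenzene; 5 (±)-1-[3,4-bis(benzyloxy)phenyl]prop-2-yn-1-ol
Product: 6 (±)-(E)-1-[3,4-bis(benzyloxy)phenyl]-5-[4-(benzyloxy)-3-methoxyphenyl]pent-4-en-2-yn-1-ol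
Conditions: PdCl2(PPh3)2 (2 mol %), CuI (4 mol %), Et3N (3 equiv), THF, degassed, rt
Reagents that add atoms: none
Why: Sonogashira coupling; oxidative addition of the alkenyl iodide to zerovalent palladium and the reductive elimination both go with retention, so the E geometry is carried over. The free carbinol is tolerated, and because the alkenyl partner is electron-rich, base-induced isomerisation of the propargylic alcohol to an enone is not expected at room temperature.

Step 4
Reactants: 6 (±)-(E)-1-[3,4-bis(benzyloxy)phenyl]-5-[4-(benzyloxy)-3-methoxyphenyl]pent-4-en-2-yn-1-ol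
Product: 7 (E)-1-[3,4-bis(benzyloxy)phenyl]-5-[4-(benzyloxy)-3-methoxyphenyl]pent-4-en-2-yn-1-one
Conditions: activated MnO2 (15 equiv), CH2Cl2, rt
Reagents that add atoms: none
Why: MnO2 oxidation of an alcohol that is both benzylic and propargylic. The neutral heterogeneous oxidant leaves the alkene, the alkyne and the ethers untouched.

Step 5
Reactants: 8 5,5-dimethylcyclohexane-1,3-dione (dimedone)
Product: 9 5,5-dimethyl-1,3-bis[(trimethylsilyl)oxy]cyclohexa-1,3-diene
Conditions: TMSOTf (2.3 equiv), Et3N (3 equiv), Et2O, 0 °C to rt; phase separation, distillation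
Reagents that add atoms: trimethylsilyl trifluoromethanesulfonate, C[Si](C)(C)OS(=O)(=O)C(F)(F)F
Why: Double soft enolisation and O-silylation of a 1,3-diketone with a silyl triflate and a tertiary amine. The symmetry of 8 allows only one 1,3-bis(silyloxy)-1,3-diene, and the quaternary carbon blocks its aromatisation.

Step 6
Reactants: 7 (E)-1-[3,4-bis(benzyloxy)phenyl]-5-[4-(benzyloxy)-3-methoxyphenyl]pent-4-en-2-yn-1-one; 9 5,5-dimethyl-1,3-bis[(trimethylsilyl)oxy]cyclohexa-1,3-diene
Product: 12 [3,4-bis(benzyloxy)phenyl]{2-[(E)-2-(4-benzyloxy-3-methoxyphenyl)ethenyl]-4,6-dihydroxyphenyl}methanone, via bicyclooctadiene adduct 10 (not isolated), via bis(trimethylsilyl) ether 11 (not isolated)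
Conditions: 9 (4 equiv), o-xylene (2 M), BHT (cat.), sealed tube, Ar, dark, 150 °C; then 1 M aq HCl, THF, rt
Reagents that add atoms: none
Why: Alder–Rickert reaction, that is a normal-electron-demand Diels–Alder addition of a cyclohexa-1,3-diene to an alkyne followed by retro-Diels–Alder loss of the two-carbon bridge; the closest known case is the thermal benzannulation of alkynoates and alkynones with 1,3-bis(silyloxy)cyclohexa-1,3-dienes to give resorcinols. Diene 9 is locked s-cis, and both silyloxy groups raise its HOMO and reinforce each other at the unsubstituted terminus C4, while the LUMO of 7 is largest at the alkyne carbon β to the ketone. Hence C4 of 9 should bond to the styryl-bearing carbon (new bond C6–C1 of ring A) and the silyloxy-bearing C1 of 9 to the aroyl-bearing carbon (new bond C3–C2), in a concerted but asynchronous intermolecular (4+2) closure that forms the six-membered ring of 10; a stepwise Michael-type path would give the same pairing. At the reaction temperature 10 loses its CMe2–CH2 bridge as 2-methylpropene, irreversibly because of aromatisation and escape of the gas, so ring A appears with O on C3 and C5, H on C4 and C6, the aroyl group on C2 and the styryl group on C1, all fixed by the one orientation. The two bridgehead stereocentres of 10 form as a racemate and vanish on aromatisation, and C7=C8 is a spectator whose E geometry has no thermal path to scramble under neutral conditions. Site selectivity (alkyne against C7=C8) is secured because only the triple bond is directly conjugated to the carbonyl group, whereas the alkene is 1,2-disubstituted and carries the donor ring B. The neutral medium leaves the benzyl ethers untouched, and dilute acid then cleaves the two aryl trimethylsilyl ethers of 11.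

Step 7
Reactants: 12 [3,4-bis(benzyloxy)phenyl]{2-[(E)-2-(4-benzyloxy-3-methoxyphenyl)ethenyl]-4,6-dihydroxyphenyl}methanone
Product: 13 4-[3,4-bis(benzyloxy)benzoyl]-5-[(E)-2-(4-benzyloxy-3-methoxyphenyl)ethenyl]-1,3-phenylene diethyl biscarbonate
Conditions: ClCO2Et (2.5 equiv), Et3N (3 equiv), DMAP (5 mol %), THF, 0 °C
Reagents that add atoms: ethyl chloroformate, CCOC(=O)Cl
Why: O-Acylation of phenols with a chloroformate; DMAP helps with the hydrogen-bonded C3 hydroxyl. The carbonates remove the phenoxide deactivation of the ketone and place the leaving group for step 8 on the C3 oxygen.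

Step 8
Reactants: 13 4-[3,4-bis(benzyloxy)benzoyl]-5-[(E)-2-(4-benzyloxy-3-methoxyphenyl)ethenyl]-1,3-phenylene diethyl biscarbonate
Product: 16 4-[3,4-bis(benzyloxy)benzyl]-5-[(E)-2-(4-benzyloxy-3-methoxyphenyl)ethenyl]benzene-1,3-diol, via ortho-quinone methide 14 (not isolated), via monocarbonate 15 (not isolated)
Conditions: NaBH4 (6 equiv), THF–H2O, 0 °C to rt; then 2 M aq NaOH, N2, rt; mild acidic work-up
Reagents that add atoms: none
Why: ortho-Acyloxy-assisted deoxygenation of a phenone; hydride adds to C9=O, the C3 carbonate migrates to the new alkoxide through a six-membered transition state, and the phenoxide expels ethyl carbonate to give 14, which takes up a second hydride at C9 to give 15. No acid and no free C9 cation are involved, so C7=C8 is neither protonated nor drawn into a ring closure. Hydroxide then removes the remaining C5 carbonate while the catechol is still benzylated.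

Step 9
Reactants: 16 4-[3,4-bis(benzyloxy)benzyl]-5-[(E)-2-(4-benzyloxy-3-methoxyphenyl)ethenyl]benzene-1,3-diol
Product: 17 gnetupendin B, 4-(3,4-dihydroxybenzyl)-5-[(E)-2-(4-hydroxy-3-methoxyphenyl)ethenyl]benzene-1,3-diol
Conditions: BCl3 (8 equiv), C6HMe5 (12 equiv), CH2Cl2, −78 °C; MeOH–H2O quench at −78 °C
Reagents that add atoms: none
Why: Lewis acid cleavage of aryl benzyl ethers with pentamethylbenzene as a non-basic cation scavenger; no hydrogen is used, so C7=C8 survives. At −78 °C the primary methyl ether is cleaved far more slowly than the benzyl ethers, and the ring A phenols are tied up as borates during the reaction.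

## Compound list

1 | 4-(benzyloxy)-3-methoxybenzaldehyde | COc1cc(C=O)ccc1OCc1ccccc1 | starting material
2 | 1-(benzyloxy)-4-[(E)-2-iodoethenyl]-2-methoxybenzene | COc1cc(/C=C/I)ccc1OCc1ccccc1 | intermediate
3 | 3,4-bis(benzyloxy)benzaldehyde | O=Cc1ccc(OCc2ccccc2)c(OCc2ccccc2)c1 | starting material
4 | ethynylmagnesium bromide | C#C[Mg]Br | starting material
5 | (±)-1-[3,4-bis(benzyloxy)phenyl]prop-2-yn-1-ol | C#CC(O)c1ccc(OCc2ccccc2)c(OCc2ccccc2)c1 | intermediate
6 | (±)-(E)-1-[3,4-bis(benzyloxy)phenyl]-5-[4-(benzyloxy)-3-methoxyphenyl]pent-4-en-2-yn-1-ol | COc1cc(/C=C/C#CC(O)c2ccc(OCc3ccccc3)c(OCc3ccccc3)c2)ccc1OCc1ccccc1 | intermediate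
7 | (E)-1-[3,4-bis(benzyloxy)phenyl]-5-[4-(benzyloxy)-3-methoxyphenyl]pent-4-en-2-yn-1-one | COc1cc(/C=C/C#CC(=O)c2ccc(OCc3ccccc3)c(OCc3ccccc3)c2)ccc1OCc1ccccc1 | intermediate
8 | 5,5-dimethylcyclohexane-1,3-dione (dimedone) | CC1(C)CC(=O)CC(=O)C1 | starting material
9 | 5,5-dimethyl-1,3-bis[(trimethylsilyl)oxy]cyclohexa-1,3-diene | CC1(C)CC(O[Si](C)(C)C)=CC(O[Si](C)(C)C)=C1 | intermediate
10 | (±)-bicyclo[2.2.2]octa-2,5-diene adduct of 7 and 9 (silyloxy bridgehead next to the aroyl-bearing alkene carbon, CH bridgehead next to the styryl-bearing carbon, CMe2–CH2 bridge) | COc1cc(/C=C/C2=C(C(=O)c3ccc(OCc4ccccc4)c(OCc4ccccc4)c3)C3(O[Si](C)(C)C)C=C(O[Si](C)(C)C)C2C(C)(C)C3)ccc1OCc1ccccc1 | intermediate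
11 | [3,4-bis(benzyloxy)phenyl]{2-[(E)-2-(4-benzyloxy-3-methoxyphenyl)ethenyl]-4,6-bis[(trimethylsilyl)oxy]phenyl}methanone | COc1cc(/C=C/c2cc(O[Si](C)(C)C)cc(O[Si](C)(C)C)c2C(=O)c2ccc(OCc3ccccc3)c(OCc3ccccc3)c2)ccc1OCc1ccccc1 | intermediate
12 | [3,4-bis(benzyloxy)phenyl]{2-[(E)-2-(4-benzyloxy-3-methoxyphenyl)ethenyl]-4,6-dihydroxyphenyl}methanone | COc1cc(/C=C/c2cc(O)cc(O)c2C(=O)c2ccc(OCc3ccccc3)c(OCc3ccccc3)c2)ccc1OCc1ccccc1 | intermediate
13 | 4-[3,4-bis(benzyloxy)benzoyl]-5-[(E)-2-(4-benzyloxy-3-methoxyphenyl)ethenyl]-1,3-phenylene diethyl biscarbonate | COc1cc(/C=C/c2cc(OC(=O)OCC)cc(OC(=O)OCC)c2C(=O)c2ccc(OCc3ccccc3)c(OCc3ccccc3)c2)ccc1OCc1ccccc1 | intermediate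
14 | ortho-quinone methide: 4-[3,4-bis(benzyloxy)benzylidene]-5-[(E)-2-(4-benzyloxy-3-methoxyphenyl)ethenyl]-3-oxocyclohexa-1,5-dien-1-yl ethyl carbonate | CCOC(=O)OC1=CC(=O)C(=Cc2ccc(OCc3ccccc3)c(OCc3ccccc3)c2)C(/C=C/c2ccc(OCc3ccccc3)c(OC)c2)=C1 | intermediate
15 | 4-[3,4-bis(benzyloxy)benzyl]-3-[(E)-2-(4-benzyloxy-3-methoxyphenyl)ethenyl]-5-hydroxyphenyl ethyl carbonate | COc1cc(/C=C/c2cc(OC(=O)OCC)cc(O)c2Cc2ccc(OCc3ccccc3)c(OCc3ccccc3)c2)ccc1OCc1ccccc1 | intermediate
16 | 4-[3,4-bis(benzyloxy)benzyl]-5-[(E)-2-(4-benzyloxy-3-methoxyphenyl)ethenyl]benzene-1,3-diol | COc1cc(/C=C/c2cc(O)cc(O)c2Cc2ccc(OCc3ccccc3)c(OCc3ccccc3)c2)ccc1OCc1ccccc1 | intermediate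
17 | gnetupendin B | COc1cc(/C=C/c2cc(O)cc(O)c2Cc2ccc(O)c(O)c2)ccc1O | target

## Step count and least certain steps

Total step count: 9. The longest linear sequence is 7 steps (2, 3, 4, 6, 7, 8, 9). The branch through step 1 is equally long, and step 5 is a one-step side branch.

**Step 6 (key step).** The most likely failure is a cycloaddition that is too slow. Donor ring B pushes electron density through C8=C7 into the ynone and raises its LUMO. Thermal oligomerisation of 7, protodesilylation of 9, and some addition across C7=C8 would then have time to compete.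

The fallback takes the donor arm out of the dienophile and closes C7=C8 afterwards.
- Starting from 3, lithiated 3,3-diethoxyprop-1-yne is added to give 1-[3,4-bis(benzyloxy)phenyl]-4,4-diethoxybut-2-yn-1-ol F1.
- MnO2 then gives 1-[3,4-bis(benzyloxy)phenyl]-4,4-diethoxybut-2-yn-1-one F2, whose alkyne bears no donor.
- The same Alder–Rickert reaction with 9, followed by an acidic work-up, should give 2-[3,4-bis(benzyloxy)benzoyl]-3,5-dihydroxybenzaldehyde F3.
- In parallel, 1 is reduced with NaBH4 to [4-(benzyloxy)-3-methoxyphenyl]methanol F4.
- PBr3 turns this into 1-(benzyloxy)-4-(bromomethyl)-2-methoxybenzene F5.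
- An Arbuzov reaction with P(OEt)3 then gives diethyl [4-(benzyloxy)-3-methoxybenzyl]phosphonate F6.
- A Horner–Wadsworth–Emmons reaction of F3 with F6 (KOt-Bu in excess, THF) forms the E alkene and comes back to the route at 12.

**Step 8.** Hydride delivery to the doubly ortho-substituted, twisted diaryl ketone may be slower than hydrolytic loss of the carbonates, which would restore the deactivating phenoxide. The transient quinone methide could also be caught by water, or by C8 of the styryl arm in a five-membered ring closure, before the second hydride arrives.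

The fallback replaces the ionic deoxygenation by a radical one.
- Starting from 12, BnBr and K2CO3 give [3,4-bis(benzyloxy)phenyl]{2,4-bis(benzyloxy)-6-[(E)-2-(4-benzyloxy-3-methoxyphenyl)ethenyl]phenyl}methanone F7.
- LiAlH4 gives the corresponding benzhydrol F8.
- NaH, CS2 and MeI give its O-benzhydryl S-methyl xanthate F9.
- A Barton–McCombie reduction (Bu3SnH, AIBN, toluene, 80 °C) gives the perbenzylated diarylmethane F10. Closure of the C9 radical on the styryl arm would have to be 4-exo or 5-endo and is disfavoured.
- The conditions of step 9 applied to F10 come back to the route at 17.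

**Step 9.** Three processes are the likely problems:
- transfer of benzyl cations to the nucleophilic positions C4 and C6 of the free resorcinol ring;
- chelation-assisted loss of the methyl ether once the neighbouring oxygen of ring B is bound to boron;
- acid-induced reactions at C7=C8 on warming.

The fallback deactivates ring A before the debenzylation.
- Starting from 16, Ac2O and pyridine give 4-[3,4-bis(benzyloxy)benzyl]-5-[(E)-2-(4-benzyloxy-3-methoxyphenyl)ethenyl]-1,3-phenylene diacetate F11.
- BCl3 and C6HMe5 at −78 °C give 4-(3,4-dihydroxybenzyl)-5-[(E)-2-(4-hydroxy-3-methoxyphenyl)ethenyl]-1,3-phenylene diacetate F12, which can be purified as a less oxidisable compound.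
- Acid-catalysed methanolysis (AcCl in MeOH, rt) comes back to the route at 17.

**Step 1.** E selectivity may be incomplete, and light may isomerise the electron-rich iodoalkene. Either would be carried into every later compound. A large excess of air-sensitive CrCl2 is also needed.

The fallback builds the alkene by condensation and exchanges carboxyl for iodine.
- Starting from 1, a Knoevenagel–Doebner condensation with malonic acid (pyridine, piperidine, 90 °C) gives (E)-3-[4-(benzyloxy)-3-methoxyphenyl]prop-2-enoic acid F13.
- A catalytic Hunsdiecker-type iododecarboxylation (NIS, LiOAc cat., MeCN–H2O) comes back to the route at 2.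

## Further compounds

F1 | step 6 | 1-[3,4-bis(benzyloxy)phenyl]-4,4-diethoxybut-2-yn-1-ol | CCOC(OCC)C#CC(O)c1ccc(OCc2ccccc2)c(OCc2ccccc2)c1
F2 | step 6 | 1-[3,4-bis(benzyloxy)phenyl]-4,4-diethoxybut-2-yn-1-one | CCOC(OCC)C#CC(=O)c1ccc(OCc2ccccc2)c(OCc2ccccc2)c1
F3 | step 6 | 2-[3,4-bis(benzyloxy)benzoyl]-3,5-dihydroxybenzaldehyde | O=Cc1cc(O)cc(O)c1C(=O)c1ccc(OCc2ccccc2)c(OCc2ccccc2)c1
F4 | step 6 | [4-(benzyloxy)-3-methoxyphenyl]methanol | COc1cc(CO)ccc1OCc1ccccc1
F5 | step 6 | 1-(benzyloxy)-4-(bromomethyl)-2-methoxybenzene | COc1cc(CBr)ccc1OCc1ccccc1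
F6 | step 6 | diethyl [4-(benzyloxy)-3-methoxybenzyl]phosphonate | CCOP(=O)(Cc1ccc(OCc2ccccc2)c(OC)c1)OCC
F7 | step 8 | [3,4-bis(benzyloxy)phenyl]{2,4-bis(benzyloxy)-6-[(E)-2-(4-benzyloxy-3-methoxyphenyl)ethenyl]phenyl}methanone | COc1cc(/C=C/c2cc(OCc3ccccc3)cc(OCc3ccccc3)c2C(=O)c2ccc(OCc3ccccc3)c(OCc3ccccc3)c2)ccc1OCc1ccccc1
F8 | step 8 | (±)-[3,4-bis(benzyloxy)phenyl]{2,4-bis(benzyloxy)-6-[(E)-2-(4-benzyloxy-3-methoxyphenyl)ethenyl]phenyl}methanol | COc1cc(/C=C/c2cc(OCc3ccccc3)cc(OCc3ccccc3)c2C(O)c2ccc(OCc3ccccc3)c(OCc3ccccc3)c2)ccc1OCc1ccccc1
F9 | step 8 | (±)-O-benzhydryl S-methyl xanthate of F8 | COc1cc(/C=C/c2cc(OCc3ccccc3)cc(OCc3ccccc3)c2C(OC(=S)SC)c2ccc(OCc3ccccc3)c(OCc3ccccc3)c2)ccc1OCc1ccccc1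
F10 | step 8 | 1,5-bis(benzyloxy)-2-[3,4-bis(benzyloxy)benzyl]-3-[(E)-2-(4-benzyloxy-3-methoxyphenyl)ethenyl]benzene | COc1cc(/C=C/c2cc(OCc3ccccc3)cc(OCc3ccccc3)c2Cc2ccc(OCc3ccccc3)c(OCc3ccccc3)c2)ccc1OCc1ccccc1
F11 | step 9 | 4-[3,4-bis(benzyloxy)benzyl]-5-[(E)-2-(4-benzyloxy-3-methoxyphenyl)ethenyl]-1,3-phenylene diacetate | COc1cc(/C=C/c2cc(OC(C)=O)cc(OC(C)=O)c2Cc2ccc(OCc3ccccc3)c(OCc3ccccc3)c2)ccc1OCc1ccccc1
F12 | step 9 | 4-(3,4-dihydroxybenzyl)-5-[(E)-2-(4-hydroxy-3-methoxyphenyl)ethenyl]-1,3-phenylene diacetate | COc1cc(/C=C/c2cc(OC(C)=O)cc(OC(C)=O)c2Cc2ccc(O)c(O)c2)ccc1O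
F13 | step 1 | (E)-3-[4-(benzyloxy)-3-methoxyphenyl]prop-2-enoic acid | COc1cc(/C=C/C(=O)O)ccc1OCc1ccccc1
A1 | alternative 1 | isorhapontigenin | COc1cc(/C=C/c2cc(O)cc(O)c2)ccc1O
A2 | alternative 1 | 3,4-dihydroxybenzyl alcohol | OCc1ccc(O)c(O)c1
A3 | alternative 1 | 2-[3,4-bis(benzyloxy)benzyl]-3,5-bis(benzyloxy)benzaldehyde | O=Cc1cc(OCc2ccccc2)cc(OCc2ccccc2)c1Cc1ccc(OCc2ccccc2)c(OCc2ccccc2)c1
A4 | alternative 2 | 3,5-bis(benzyloxy)-2-(trimethylsilyl)phenyl trifluoromethanesulfonate | C[Si](C)(C)c1c(OCc2ccccc2)cc(OCc2ccccc2)cc1OS(=O)(=O)C(F)(F)F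
A5 | alternative 2 | 3,4-bis(benzyloxy)benzyl bromide | BrCc1ccc(OCc2ccccc2)c(OCc2ccccc2)c1
A6 | alternative 2 | 1-(benzyloxy)-4-ethenyl-2-methoxybenzene | C=Cc1ccc(OCc2ccccc2)c(OC)c1
A7 | alternative 3 | 4-(benzyloxy)-6-[(E)-2-(4-benzyloxy-3-methoxyphenyl)ethenyl]-2H-pyran-2-one | COc1cc(/C=C/c2cc(OCc3ccccc3)cc(=O)o2)ccc1OCc1ccccc1
A8 | alternative 3 | {3-[3,4-bis(benzyloxy)phenyl]prop-1-yn-1-yl}oxy(triisopropyl)silane | CC(C)[Si](OC#CCc1ccc(OCc2ccccc2)c(OCc2ccccc2)c1)(C(C)C)C(C)C
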